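Ring A is built rather than decorated: a Danheiser benzannulation of 3-ethoxycyclobutenone with a prenyl-bearing triisopropylsilyloxyalkyne forms C8a–C8, C7–C6 and C4a–C8a in one heating operation. It exploits the pentasubstituted ring A, whose three oxygens (O1, O5, O7) must be told apart and whose C8 prenyl lies between O1 and O7. The product carries O1 as the only free hydroxyl, O7 as a silyl ether, O5 as an ethyl ether and C4a–H as the only free ortho position. Chelation-directed formylation at C4a, homologation to the ketone, Baker–Venkataraman acyl transfer with a bis-silylated ring B acid and cyclodehydration then close ring C through O1. Peri-chelated MgI2 cleavage frees O5 and fluoride ends the route.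

Key step: step 2

Remark: 1, 2, 6, 14 and 18 are taken as purchasable; ring B is carried as silyl ethers rather than acetals so that no aqueous acid is needed once both prenyl groups are in place.

Step 1
Reactants: 1 ethyl 4-methylpent-3-enoate; 2 triisopropylsilyl trifluoromethanesulfonate
Product: 5 siloxyalkyne 5-methyl-1-(triisopropylsilyloxy)hex-4-en-1-yne, via dibromo enolate 3 (not isolated), via lithium ynolate 4 (not isolated)
Conditions: CH2Br2, lithium 2,2,6,6-tetramethylpiperidide (2.2 equiv), THF, −78 °C; n-BuLi, −78 → 20 °C; then 2, −78 → 0 °C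
Reagents that add atoms: dibromomethane, BrCBr
Why: Kowalski ester homologation, in which LiCHBr2 adds to the ester, the derived dibromo enolate 3 undergoes bromine–lithium exchange and 1,2-shift of the alkyl group to ynolate 4, and the bulky silyl triflate then silylates oxygen rather than carbon; no stereocentre is formed.

Step 2
Reactants: 5 siloxyalkyne 5-methyl-1-(triisopropylsilyloxy)hex-4-en-1-yne; 6 3-ethoxycyclobut-2-en-1-one
Product: 11 5-ethoxy-2-(3-methylbut-2-en-1-yl)-3-(triisopropylsilyloxy)phenol, via vinylketene 7 (not isolated), via vinylcyclobutenone 8 (not isolated), via dienylketene 9 (not isolated), via cyclohexadienone 10 (not isolated)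
Conditions: PhMe, 80 → 110 °C, sealed tube, 5 in slight excess
Reagents that add atoms: none
Why: Danheiser benzannulation: on heating, 6 undergoes conrotatory four-electron ring opening to vinylketene 7, whose ketene unit is trapped in a [2+2] cycloaddition by the electron-rich triple bond of 5 to give 8 (C8a–C8 and C7–C6). A second four-electron opening of 8 gives dienylketene 9, and ring A is closed by a thermal, disrotatory six-electron electrocyclisation (C4a–C8a) to dienone 10, which tautomerises to phenol 11. The closest known reaction type is the thermal union of cyclobutenones with trialkylsilyloxyalkynes to give monosilylated resorcinols. No stereocentre survives, since the racemic centre of 8 is lost on ring opening. The step needs one regiochemical outcome, and the polarisation of the ynol ether secures it: its β-carbon, the one carrying the prenyl group, is the nucleophilic terminus and bonds to the ketene carbonyl carbon, so the prenyl group ends up between the new hydroxyl (O1) and the silyl ether (O7), with OEt at C5 and C4a–H as the only free position ortho to the hydroxyl. Chemoselectivity follows from the same polarisation, since neither trisubstituted alkene competes with the ynol ether for the ketene, and the bulky triisopropylsilyl group holds back silyl transfer.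

Step 3
Reactants: 11 5-ethoxy-2-(3-methylbut-2-en-1-yl)-3-(triisopropylsilyloxy)phenol
Product: 13 6-ethoxy-2-hydroxy-3-(3-methylbut-2-en-1-yl)-4-(triisopropylsilyloxy)benzaldehyde, via hydroxymethyl phenol 12 (not isolated)
Conditions: MgCl2, Et3N, (CH2O)n, MeCN, reflux; dilute HCl work-up
Reagents that add atoms: formaldehyde (as paraformaldehyde), C=O
Why: Casnati–Skattebøl ortho-formylation, in which the magnesium phenoxide delivers formaldehyde within a chelate to the only free carbon ortho to the free hydroxyl (C4a) and a second formaldehyde oxidises the hydroxymethyl intermediate 12 by Oppenauer-type hydride transfer; C6 cannot react by this chelated pathway.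

Step 4
Reactants: 13 6-ethoxy-2-hydroxy-3-(3-methylbut-2-en-1-yl)-4-(triisopropylsilyloxy)benzaldehyde; 14 5-bromo-2-methylpent-2-ene
Product: 16 3-ethoxy-2-(1-hydroxy-5-methylhex-4-en-1-yl)-6-(3-methylbut-2-en-1-yl)-5-(triisopropylsilyloxy)phenol, via Grignard reagent 15 (not isolated)
Conditions: 14, Mg, THF, 40 °C (gives 15); 13 added to 15 (3 equiv), THF, 0 → 20 °C; cold H2O/NH4Cl; crude 16 used at once
Reagents that add atoms: none
Why: Grignard 1,2-addition, in which the first equivalent forms the magnesium phenoxide and a further one adds to the chelated aldehyde; the new carbinol centre forms as a racemate and is removed in step 5, and the acid-labile benzylic alcohol is therefore not purified.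

Step 5
Reactants: 16 3-ethoxy-2-(1-hydroxy-5-methylhex-4-en-1-yl)-6-(3-methylbut-2-en-1-yl)-5-(triisopropylsilyloxy)phenol
Product: 17 1-[6-ethoxy-2-hydroxy-3-(3-methylbut-2-en-1-yl)-4-(triisopropylsilyloxy)phenyl]-5-methylhex-4-en-1-one
Conditions: MnO2 (activated, excess), CH2Cl2, 20 °C
Reagents that add atoms: none
Why: Selective MnO2 oxidation of a benzylic alcohol to the hydrogen-bonded ortho-hydroxyaryl ketone under neutral conditions that should leave both alkenes, the silyl ether and the phenol untouched; the carbinol stereocentre is erased.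

Step 6
Reactants: 18 2,4-dihydroxybenzoic acid; 2 triisopropylsilyl trifluoromethanesulfonate
Product: 20 2,4-bis(triisopropylsilyloxy)benzoic acid, via silyl ester 19 (not isolated)
Conditions: 2 (3.3 equiv), Et3N, CH2Cl2, 0 → 20 °C; then K2CO3, THF/H2O, 0 → 20 °C; citric acid work-up
Reagents that add atoms: none
Why: Exhaustive O-silylation followed by selective hydrolysis of the silyl ester, which is far more labile to aqueous carbonate than the two hindered aryl silyl ethers; the triisopropylsilyl group is chosen for ring B because it should not migrate from O2' to a neighbouring enolate oxygen in step 7.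

Step 7
Reactants: 17 1-[6-ethoxy-2-hydroxy-3-(3-methylbut-2-en-1-yl)-4-(triisopropylsilyloxy)phenyl]-5-methylhex-4-en-1-one; 20 2,4-bis(triisopropylsilyloxy)benzoic acid
Product: 23 1-[2,4-bis(triisopropylsilyloxy)phenyl]-3-[6-ethoxy-2-hydroxy-3-(3-methylbut-2-en-1-yl)-4-(triisopropylsilyloxy)phenyl]-2-(3-methylbut-2-en-1-yl)propane-1,3-dione, via acid chloride 21 (not isolated), via aryl ester 22 (not isolated)
Conditions: 20, 1-chloro-N,N,2-trimethylprop-1-en-1-amine, CH2Cl2, 20 °C (gives 21); 17, LiN(SiMe3)2 (3.3 equiv), THF, −78 °C, then 21, −78 → 20 °C; aq NH4Cl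
Reagents that add atoms: none
Why: Baker–Venkataraman rearrangement in its one-pot form with excess lithium amide, in which the acid chloride (made under neutral conditions) acylates the phenoxide, the ketone enolate attacks the aryl ester through a six-membered transition state and the stabilised 1,3-diketonate drives the transfer; the C2 centre of 23 is racemic and labile and becomes sp2 in step 8.

Step 8
Reactants: 23 1-[2,4-bis(triisopropylsilyloxy)phenyl]-3-[6-ethoxy-2-hydroxy-3-(3-methylbut-2-en-1-yl)-4-(triisopropylsilyloxy)phenyl]-2-(3-methylbut-2-en-1-yl)propane-1,3-dione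
Product: 25 2-[2,4-bis(triisopropylsilyloxy)phenyl]-5-ethoxy-3,8-bis(3-methylbut-2-en-1-yl)-7-(triisopropylsilyloxy)-4H-chromen-4-one, via hemiketal 24 (not isolated)
Conditions: TsOH·H2O (10 mol %), PhMe, 40 °C
Reagents that add atoms: none
Why: Acid-catalysed cyclodehydration of an ortho-hydroxyaryl 1,3-diketone, in which the only free phenol (O1) adds to the ring B ketone to give hemiketal 24 and water is lost; because O5 is still an ethyl ether and O2' a silyl ether, ring C can close only through O1, which places the prenyl group at C8 and not C6, and once ring C has formed no free phenol remains beside either prenyl group.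

Step 9
Reactants: 25 2-[2,4-bis(triisopropylsilyloxy)phenyl]-5-ethoxy-3,8-bis(3-methylbut-2-en-1-yl)-7-(triisopropylsilyloxy)-4H-chromen-4-one
Product: 26 2-[2,4-bis(triisopropylsilyloxy)phenyl]-5-hydroxy-3,8-bis(3-methylbut-2-en-1-yl)-7-(triisopropylsilyloxy)-4H-chromen-4-one
Conditions: MgI2·OEt2 (5 equiv), THF/PhMe, 70 °C; aq Na2S2O3/NH4Cl
Reagents that add atoms: none
Why: Chelation-assisted ether cleavage, in which MgI2 binds between the C4 carbonyl and the peri O5 and iodide removes the ethyl group by SN2; only the peri ether is activated, no protic acid is present and every other oxygen is capped, so the prenyl groups should survive, as they are known to do when this reagent cleaves a peri methyl ether in an 8-prenylated flavanone, and any partial loss of silyl groups would be harmless because step 10 removes them all.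

Step 10
Reactants: 26 2-[2,4-bis(triisopropylsilyloxy)phenyl]-5-hydroxy-3,8-bis(3-methylbut-2-en-1-yl)-7-(triisopropylsilyloxy)-4H-chromen-4-one
Product: 27 kuwanon C 2-(2,4-dihydroxyphenyl)-5,7-dihydroxy-3,8-bis(3-methylbut-2-en-1-yl)-4H-chromen-4-one
Conditions: Bu4NF (3.5 equiv), AcOH (3.5 equiv), THF, 0 → 20 °C
Reagents that add atoms: none
Why: Fluoride-mediated cleavage of the three aryl silyl ethers, buffered with acetic acid so that the polyphenol is not held under strongly basic conditions; neither prenyl group reacts with fluoride and the target has no stereocentre.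

Compound list
1 | ethyl 4-methylpent-3-enoate | CCOC(=O)CC=C(C)C | starting material
2 | triisopropylsilyl trifluoromethanesulfonate | CC(C)[Si](OS(=O)(=O)C(F)(F)F)(C(C)C)C(C)C | starting material
3 | lithium 1,1-dibromo-5-methylhexa-1,4-dien-2-olate | [Li+].[O-]C(CC=C(C)C)=C(Br)Br | intermediate (not isolated)
4 | lithium 5-methylhex-4-en-1-yn-1-olate | [Li+].[O-]C#CCC=C(C)C | intermediate (not isolated)
5 | 5-methyl-1-(triisopropylsilyloxy)hex-4-en-1-yne | CC(C)=CCC#CO[Si](C(C)C)(C(C)C)C(C)C | intermediate
6 | 3-ethoxycyclobut-2-en-1-one | CCOC1=CC(=O)C1 | starting material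
7 | 3-ethoxybuta-1,3-dien-1-one | C=C(OCC)C=C=O | intermediate (not isolated)
8 | 4-(1-ethoxyethenyl)-2-(3-methylbut-2-en-1-yl)-3-(triisopropylsilyloxy)cyclobut-2-en-1-one (racemic) | O=C1C(CC=C(C)C)=C(O[Si](C(C)C)(C(C)C)C(C)C)C1C(OCC)=C | intermediate (not isolated)
9 | (3E)-5-ethoxy-2-(3-methylbut-2-en-1-yl)-3-(triisopropylsilyloxy)hexa-1,3,5-trien-1-one (ketene and ethoxyvinyl groups cis across C3=C4) | O=C=C(CC=C(C)C)/C(O[Si](C(C)C)(C(C)C)C(C)C)=C\C(OCC)=C | intermediate (not isolated)
10 | 5-ethoxy-2-(3-methylbut-2-en-1-yl)-3-(triisopropylsilyloxy)cyclohexa-2,4-dien-1-one | O=C1C(CC=C(C)C)=C(O[Si](C(C)C)(C(C)C)C(C)C)C=C(OCC)C1 | intermediate (not isolated)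
11 | 5-ethoxy-2-(3-methylbut-2-en-1-yl)-3-(triisopropylsilyloxy)phenol | CCOc1cc(O)c(CC=C(C)C)c(O[Si](C(C)C)(C(C)C)C(C)C)c1 | intermediate
12 | 3-ethoxy-2-(hydroxymethyl)-6-(3-methylbut-2-en-1-yl)-5-(triisopropylsilyloxy)phenol (present as its magnesium chelate) | CCOc1cc(O[Si](C(C)C)(C(C)C)C(C)C)c(CC=C(C)C)c(O)c1CO | intermediate (not isolated)
13 | 6-ethoxy-2-hydroxy-3-(3-methylbut-2-en-1-yl)-4-(triisopropylsilyloxy)benzaldehyde | CCOc1cc(O[Si](C(C)C)(C(C)C)C(C)C)c(CC=C(C)C)c(O)c1C=O | intermediate
14 | 5-bromo-2-methylpent-2-ene | CC(C)=CCCBr | starting material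
15 | (4-methylpent-3-en-1-yl)magnesium bromide | CC(C)=CCC[Mg]Br | intermediate (not isolated)
16 | 3-ethoxy-2-(1-hydroxy-5-methylhex-4-en-1-yl)-6-(3-methylbut-2-en-1-yl)-5-(triisopropylsilyloxy)phenol (racemic) | CCOc1cc(O[Si](C(C)C)(C(C)C)C(C)C)c(CC=C(C)C)c(O)c1C(O)CCC=C(C)C | intermediate
17 | 1-[6-ethoxy-2-hydroxy-3-(3-methylbut-2-en-1-yl)-4-(triisopropylsilyloxy)phenyl]-5-methylhex-4-en-1-one | CCOc1cc(O[Si](C(C)C)(C(C)C)C(C)C)c(CC=C(C)C)c(O)c1C(=O)CCC=C(C)C | intermediate
18 | 2,4-dihydroxybenzoic acid | O=C(O)c1ccc(O)cc1O | starting material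
19 | triisopropylsilyl 2,4-bis(triisopropylsilyloxy)benzoate | CC(C)[Si](OC(=O)c1ccc(O[Si](C(C)C)(C(C)C)C(C)C)cc1O[Si](C(C)C)(C(C)C)C(C)C)(C(C)C)C(C)C | intermediate (not isolated)
20 | 2,4-bis(triisopropylsilyloxy)benzoic acid | O=C(O)c1ccc(O[Si](C(C)C)(C(C)C)C(C)C)cc1O[Si](C(C)C)(C(C)C)C(C)C | intermediate
21 | 2,4-bis(triisopropylsilyloxy)benzoyl chloride | O=C(Cl)c1ccc(O[Si](C(C)C)(C(C)C)C(C)C)cc1O[Si](C(C)C)(C(C)C)C(C)C | intermediate (not isolated)
22 | 3-ethoxy-2-(5-methylhex-4-enoyl)-6-(3-methylbut-2-en-1-yl)-5-(triisopropylsilyloxy)phenyl 2,4-bis(triisopropylsilyloxy)benzoate | CCOc1cc(O[Si](C(C)C)(C(C)C)C(C)C)c(CC=C(C)C)c(OC(=O)c2ccc(O[Si](C(C)C)(C(C)C)C(C)C)cc2O[Si](C(C)C)(C(C)C)C(C)C)c1C(=O)CCC=C(C)C | intermediate (not isolated)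
23 | 1-[2,4-bis(triisopropylsilyloxy)phenyl]-3-[6-ethoxy-2-hydroxy-3-(3-methylbut-2-en-1-yl)-4-(triisopropylsilyloxy)phenyl]-2-(3-methylbut-2-en-1-yl)propane-1,3-dione (racemic at C2, with enol tautomers) | CCOc1cc(O[Si](C(C)C)(C(C)C)C(C)C)c(CC=C(C)C)c(O)c1C(=O)C(CC=C(C)C)C(=O)c1ccc(O[Si](C(C)C)(C(C)C)C(C)C)cc1O[Si](C(C)C)(C(C)C)C(C)C | intermediate
24 | 2-[2,4-bis(triisopropylsilyloxy)phenyl]-5-ethoxy-2-hydroxy-3,8-bis(3-methylbut-2-en-1-yl)-7-(triisopropylsilyloxy)chroman-4-one (racemic mixture of diastereomers) | CCOc1cc(O[Si](C(C)C)(C(C)C)C(C)C)c(CC=C(C)C)c2OC(O)(c3ccc(O[Si](C(C)C)(C(C)C)C(C)C)cc3O[Si](C(C)C)(C(C)C)C(C)C)C(CC=C(C)C)C(=O)c12 | intermediate (not isolated)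
25 | 2-[2,4-bis(triisopropylsilyloxy)phenyl]-5-ethoxy-3,8-bis(3-methylbut-2-en-1-yl)-7-(triisopropylsilyloxy)-4H-chromen-4-one | CCOc1cc(O[Si](C(C)C)(C(C)C)C(C)C)c(CC=C(C)C)c2oc(-c3ccc(O[Si](C(C)C)(C(C)C)C(C)C)cc3O[Si](C(C)C)(C(C)C)C(C)C)c(CC=C(C)C)c(=O)c12 | intermediate
26 | 2-[2,4-bis(triisopropylsilyloxy)phenyl]-5-hydroxy-3,8-bis(3-methylbut-2-en-1-yl)-7-(triisopropylsilyloxy)-4H-chromen-4-one | Oc1cc(O[Si](C(C)C)(C(C)C)C(C)C)c(CC=C(C)C)c2oc(-c3ccc(O[Si](C(C)C)(C(C)C)C(C)C)cc3O[Si](C(C)C)(C(C)C)C(C)C)c(CC=C(C)C)c(=O)c12 | intermediate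
27 | kuwanon C, 2-(2,4-dihydroxyphenyl)-5,7-dihydroxy-3,8-bis(3-methylbut-2-en-1-yl)-4H-chromen-4-one | CC(C)=CCc1c(-c2ccc(O)cc2O)oc2c(CC=C(C)C)c(O)cc(O)c2c1=O | target

Total step count: 10. Longest linear sequence: 9 steps (steps 1–5 and 7–10; step 6 is the ring B branch).

Steps most likely to fail

Step 2 (key step). The vinylogous-ester cyclobutenone 6 may open to 7 only at temperatures at which 5 is lost by 1,3-silyl shift to a silylketene, or the cascade may stall at 8. The fallback is the second-generation, photochemical form of the benzannulation; it sets out from siloxyalkyne 5 and rejoins the route at vinylketene 7. Ethyl vinyl ether is lithiated (t-BuLi, THF) and acylated with N-methoxy-N-methylacetamide to give 3-ethoxybut-3-en-2-one F1. Its lithium enolate is trifluoroacetylated (LiN(SiMe3)2, CF3CO2CH2CF3, THF, −78 °C) to 5-ethoxy-1,1,1-trifluorohex-5-ene-2,4-dione F2, which with MsN3 and Et3N in aqueous MeCN should undergo detrifluoroacetylative diazo transfer to 1-diazo-3-ethoxybut-3-en-2-one F3. Irradiation of F3 with 5 (CH2Cl2, 20 °C) should trigger a Wolff rearrangement to 7 at room temperature; 7 is trapped by 5 as before, and brief warming to 80 °C should take 8 through 9 and 10 to phenol 11.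

Step 1. The α-CH2 of 1 is both allylic and next to the ester, so deprotonation by LiCHBr2 or the amide base, followed by conjugation of the double bond, may outrun addition to the carbonyl. The fallback replaces ester homologation by oxidation of an alkynyllithium; it sets out from ester 1 and rejoins the route at ynolate 4. Reduction with i-Bu2AlH (CH2Cl2, −78 °C) gives 4-methylpent-3-enal F4, and Corey–Fuchs olefination (CBr4, PPh3, CH2Cl2, 0 °C) gives 1,1-dibromo-5-methylhexa-1,4-diene F5. n-BuLi (2.1 equiv, THF, −78 °C) converts F5 into lithium 5-methylhex-4-en-1-yn-1-ide F6, which is oxidised in the same flask with LiOOt-Bu (from t-BuOOH and LiN(SiMe3)2, −78 → 0 °C) to ynolate 4 and silylated with 2 as in step 1.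

Step 9. SN2 attack of iodide on an ethyl group is much slower than on a methyl group, so the cleavage may stall or need temperatures at which the Lewis acid begins to attack the prenyl groups. The fallback is a nucleophilic dealkylation under basic conditions after desilylation; it sets out from flavone 25 and rejoins the route at target 27. Bu4NF/AcOH (THF, 0 °C) should convert 25 into 2-(2,4-dihydroxyphenyl)-5-ethoxy-7-hydroxy-3,8-bis(3-methylbut-2-en-1-yl)-4H-chromen-4-one F7. Sodium ethanethiolate (excess, DMF, 110 °C) should then remove the ethyl group by thiolate SN2, conditions under which prenyl groups are inert, and acidification gives 27.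

Further compounds
F1 | step 2 | 3-ethoxybut-3-en-2-one | C=C(OCC)C(C)=O
F2 | step 2 | 5-ethoxy-1,1,1-trifluorohex-5-ene-2,4-dione | C=C(OCC)C(=O)CC(=O)C(F)(F)F
F3 | step 2 | 1-diazo-3-ethoxybut-3-en-2-one | C=C(OCC)C(=O)C=[N+]=[N-]
F4 | step 1 | 4-methylpent-3-enal | O=CCC=C(C)C
F5 | step 1 | 1,1-dibromo-5-methylhexa-1,4-diene | BrC(Br)=CCC=C(C)C
F6 | step 1 | lithium 5-methylhex-4-en-1-yn-1-ide | [Li+].[C-]#CCC=C(C)C
F7 | step 9 | 2-(2,4-dihydroxyphenyl)-5-ethoxy-7-hydroxy-3,8-bis(3-methylbut-2-en-1-yl)-4H-chromen-4-one | CCOc1cc(O)c(CC=C(C)C)c2oc(-c3ccc(O)cc3O)c(CC=C(C)C)c(=O)c12
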